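**Plan**
- Cuts: CO2H back to CH2OH; the 1,2-dioxane at O2–C3 (SN2 at a C3 mesylate) and at C6 (O1 and OMe removed, giving the C6 ketone); then the CH2–CH2 bond between the propargylic carbon of the ene-yne and the carbon β to C6.
- Enabling feature: ring carbon C6 (the methyl peroxyketal) is a masked ketone and the bond cut lies β,γ to it, while its other end sits next to the C≡C of the ene-yne. The cut therefore gives a ketone homoenolate, stored as a 1-substituted cyclopropanol (temporary three-membered ring), and an ene-ynyl propargylic bromide.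
- Sources: cyclopropanol from a γ-lactone (Kulinkovich), lactone from an (S)-epoxide plus ethoxyacetylene, epoxide from (S)-butanetriol acetonide; bromide from undec-1-yne plus propargyl alcohol.
- Forward: side chain (steps 1–3) and cyclopropanol (steps 4–8) are joined in step 9, which makes the C–C bond and releases the C6 ketone in one event; the dioxane ring is closed in steps 10–12 and the acid freed in steps 13–14.
- Stereochemistry: C3 from the chiral pool through one SN2 inversion (3R mesylate to 3S); C6 by thermodynamic control of the peroxyketal (axial OMe); E alkene from syn hydrozirconation.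

Key step: step 9

Remark: the C6 methyl peroxyketal is assumed to epimerise under acid through the peroxycarbenium ion, and the 3S,6R isomer (OMe axial, both carbon substituents equatorial) is assumed to be the more stable one.

**Step 1**
Reactants: 1 undec-1-yne
Product: 3 (E)-1-iodoundec-1-ene, via (E)-undec-1-enylzirconocene chloride 2 (not isolated)
Conditions: Cp2Zr(H)Cl, THF, rt; then I2, 0 °C
Reagents that add atoms: iodine, II
Why: Hydrozirconation with the Schwartz reagent adds Zr–H syn with Zr at the terminal carbon and iodinolysis of the C–Zr bond goes with retention, which fixes the E alkene.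

**Step 2**
Reactants: 3 (E)-1-iodoundec-1-ene; 4 prop-2-yn-1-ol
Product: 5 (E)-tetradec-4-en-2-yn-1-ol
Conditions: PdCl2(PPh3)2 (2 mol%), CuI (4 mol%), Et3N, THF, rt
Reagents that add atoms: none
Why: Sonogashira coupling of an alkenyl iodide with a terminal alkyne keeps the alkene geometry and tolerates the free propargylic hydroxyl.

**Step 3**
Reactants: 5 (E)-tetradec-4-en-2-yn-1-ol
Product: 6 (E)-1-bromotetradec-4-en-2-yne
Conditions: CBr4, PPh3, CH2Cl2, 0 °C
Reagents that add atoms: carbon tetrabromide, BrC(Br)(Br)Br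
Why: Appel bromination converts the primary propargylic alcohol into the bromide under neutral conditions that leave the ene-yne untouched.

**Step 4**
Reactants: 7 2-[(4S)-2,2-dimethyl-1,3-dioxolan-4-yl]ethanol
Product: 8 tert-butyl{2-[(4S)-2,2-dimethyl-1,3-dioxolan-4-yl]ethoxy}diphenylsilane
Conditions: TBDPSCl, imidazole, DMF, rt
Reagents that add atoms: tert-butyl(chloro)diphenylsilane, CC(C)(C)[Si](Cl)(c1ccccc1)c1ccccc1
Why: Silylation of the primary alcohol installs a group that should survive Lewis acid, Grignard, organozinc, peroxide and alkoxide conditions and is removed by fluoride at the end.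

**Step 5**
Reactants: 8 tert-butyl{2-[(4S)-2,2-dimethyl-1,3-dioxolan-4-yl]ethoxy}diphenylsilane
Product: 9 (2S)-4-[(tert-butyldiphenylsilyl)oxy]butane-1,2-diol
Conditions: AcOH/H2O (4:1), 40 °C
Reagents that add atoms: none
Why: Acid-catalysed acetal hydrolysis frees the 1,2-diol while the primary TBDPS ether is stable to aqueous acetic acid and the stereocentre is not involved.

**Step 6**
Reactants: 9 (2S)-4-[(tert-butyldiphenylsilyl)oxy]butane-1,2-diol
Product: 11 tert-butyl{2-[(2S)-oxiran-2-yl]ethoxy}diphenylsilane, via primary tosylate 10 (not isolated)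
Conditions: TsCl, Bu2SnO (2 mol%), Et3N, CH2Cl2, rt; then K2CO3, MeOH, rt
Reagents that add atoms: none
Why: Tin-catalysed selective tosylation of the primary hydroxyl followed by intramolecular Williamson closure by the secondary alkoxide gives the terminal epoxide without breaking any bond at the stereocentre, so the S configuration is kept.

**Step 7**
Reactants: 11 tert-butyl{2-[(2S)-oxiran-2-yl]ethoxy}diphenylsilane; 12 ethoxyacetylene
Product: 14 (5R)-5-{2-[(tert-butyldiphenylsilyl)oxy]ethyl}oxolan-2-one, via hydroxy ynol ether 13 (not isolated)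
Conditions: 12, n-BuLi, THF, −78 °C; BF3·OEt2, then 11, −78 °C; then p-TsOH·H2O, EtOH, −78 °C → rt
Reagents that add atoms: water, O
Why: BF3-promoted epoxide opening at the CH2 carbon by the lithium alkynyl ether, then acid-mediated hydration of the ynol ether and lactonisation, gives the γ-lactone with the carbinol centre untouched (the descriptor changes from S to R only through the priority rules).

**Step 8**
Reactants: 14 (5R)-5-{2-[(tert-butyldiphenylsilyl)oxy]ethyl}oxolan-2-one
Product: 15 1-{(3R)-5-[(tert-butyldiphenylsilyl)oxy]-3-hydroxypentyl}cyclopropan-1-ol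
Conditions: EtMgBr (3.5 equiv, slow addition), Ti(OiPr)4 (0.3 equiv), THF, 0 °C → rt
Reagents that add atoms: ethylmagnesium bromide, CC[Mg]Br
Why: Kulinkovich cyclopropanation of the lactone carbonyl by the titanacyclopropane made from EtMgBr and Ti(OiPr)4 gives the 1-substituted cyclopropanol, releases the ring oxygen as the free C3 alcohol and so installs the latent ketone homoenolate.

**Step 9**
Reactants: 15 1-{(3R)-5-[(tert-butyldiphenylsilyl)oxy]-3-hydroxypentyl}cyclopropan-1-ol; 6 (E)-1-bromotetradec-4-en-2-yne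
Product: 17 (3R,12E)-1-[(tert-butyldiphenylsilyl)oxy]-3-hydroxydocos-12-en-10-yn-6-one, via zinc homoenolate 16 (not isolated)
Conditions: EtZnCl (from Et2Zn + ZnCl2, 2.2 equiv), THF, 0 °C → rt; then 6 (1.3 equiv), NiCl2·glyme (10 mol%), 2,2′:6′,2″-terpyridine (12 mol%), DMA, rt
Reagents that add atoms: none
Why: Proposed new method: EtZnCl turns both hydroxyls of 15 into chlorozinc alkoxides (no transferable ethyl group stays on zinc) and the strained zinc cyclopropoxide opens by β-carbon elimination, the two ring CH2 groups being equivalent, to the β-zincio ketone 16; a (terpy)Ni(I) species then abstracts bromine from 6, the alkyl group of 16 is transferred to nickel, the propargylic radical is captured at its CH2 terminus and C(sp3)–C(sp3) reductive elimination forms the CH2–CH2 bond. The closest known reaction types are the Ni/terpyridine Negishi coupling of alkylzinc halides with propargylic bromides, which gives alkynes and not allenes, and the Cu- and Pd-mediated couplings of cyclopropanol-derived zinc homoenolates with allylic and aryl electrophiles; the union of a homoenolate with a propargylic halide under nickel has not been shown. No ring is closed (the cyclopropane is opened) and no stereocentre is formed; the remote C3 carbinol is carried through as its zinc alkoxide. The step needs regioselectivity for the propargylic CH2 over the allenyl carbon of the delocalised radical (which would give a vinylallene): the CH2 terminus is unsubstituted, keeps the ene-yne conjugation in the product, and is the site at which nickel, unlike SN2′-selective copper, is known to couple. It also needs C- over O-alkylation and no β-hydride elimination of the nickel homoenolate to the vinyl ketone, which the poorly nucleophilic zinc alkoxides and the tridentate terpyridine ligand (no free cis site) should secure.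

**Step 10**
Reactants: 17 (3R,12E)-1-[(tert-butyldiphenylsilyl)oxy]-3-hydroxydocos-12-en-10-yn-6-one
Product: 18 (3R,12E)-1-[(tert-butyldiphenylsilyl)oxy]-6-oxodocos-12-en-10-yn-3-yl methanesulfonate
Conditions: MsCl, Et3N, CH2Cl2, −20 °C
Reagents that add atoms: methanesulfonyl chloride, CS(=O)(=O)Cl
Why: Mesylation forms an O–S bond only, so C3 keeps its R configuration and becomes the electrophile for the later SN2 ring closure, the open-chain hydroxy ketone being trapped in preference to the minor cyclic hemiketal.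

**Step 11**
Reactants: 18 (3R,12E)-1-[(tert-butyldiphenylsilyl)oxy]-6-oxodocos-12-en-10-yn-3-yl methanesulfonate
Product: 19 (3R,12E)-1-[(tert-butyldiphenylsilyl)oxy]-6-hydroperoxy-6-methoxydocos-12-en-10-yn-3-yl methanesulfonate (C6 epimers)
Conditions: urea·H2O2 (10 equiv), Sc(OTf)3 (10 mol%), MeOH, rt
Reagents that add atoms: hydrogen peroxide (from urea–hydrogen peroxide), OO; methanol, CO
Why: Lewis-acid-catalysed hydroperoxyketalisation of the ketone (capture of the oxocarbenium ion by H2O2 and MeOH) should give the α-methoxy hydroperoxide without affecting the ene-yne, the mesylate or the silyl ether, the C6 configuration being left uncontrolled at this stage.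

**Step 12**
Reactants: 19 (3R,12E)-1-[(tert-butyldiphenylsilyl)oxy]-6-hydroperoxy-6-methoxydocos-12-en-10-yn-3-yl methanesulfonate (C6 epimers)
Product: 21 tert-butyl{2-[(3S,6R)-6-[(6E)-hexadec-6-en-4-yn-1-yl]-6-methoxy-1,2-dioxan-3-yl]ethoxy}diphenylsilane, via C6-epimeric 1,2-dioxane 20 (not isolated)
Conditions: KOtBu (1.05 equiv), 18-crown-6, THF, 0 °C; then CSA (0.3 equiv), MeOH, rt
Reagents that add atoms: methanol, CO
Why: Intramolecular alkylation of the hydroperoxyketal anion (6-exo-tet SN2) closes the 1,2-dioxane with inversion at C3 (3R mesylate to 3S), and acid-catalysed methanol exchange through the ring peroxycarbenium ion should then converge C6 on the isomer with axial methoxy (anomeric effect) and both carbon substituents equatorial, which is 3S,6R.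

**Step 13**
Reactants: 21 tert-butyl{2-[(3S,6R)-6-[(6E)-hexadec-6-en-4-yn-1-yl]-6-methoxy-1,2-dioxan-3-yl]ethoxy}diphenylsilane
Product: 22 2-[(3S,6R)-6-[(6E)-hexadec-6-en-4-yn-1-yl]-6-methoxy-1,2-dioxan-3-yl]ethanol
Conditions: TBAF, AcOH (1:1), THF, 0 °C → rt
Reagents that add atoms: none
Why: Fluoride-mediated desilylation buffered by acetic acid cleaves the Si–O bond without base-induced Kornblum–DeLaMare fragmentation at the C3–H next to the peroxide.

**Step 14**
Reactants: 22 2-[(3S,6R)-6-[(6E)-hexadec-6-en-4-yn-1-yl]-6-methoxy-1,2-dioxan-3-yl]ethanol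
Product: 24 2-[(3S,6R)-6-[(6E)-hexadec-6-en-4-yn-1-yl]-6-methoxy-1,2-dioxan-3-yl]acetic acid, via β-peroxy aldehyde 23 (not isolated)
Conditions: TEMPO (0.2 equiv), PhI(OAc)2 (2.5 equiv), MeCN/H2O (1:1), 0 °C → rt
Reagents that add atoms: water, O
Why: Oxoammonium (TEMPO/PhI(OAc)2) oxidation takes the primary alcohol through the aldehyde hydrate to the acid under near-neutral, non-basic conditions that should leave the peroxyketal, the C3 centre and the ene-yne intact.

**Compound list**
1 | undec-1-yne | CCCCCCCCCC#C | starting material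
2 | (E)-undec-1-enylzirconocene chloride | CCCCCCCCC/C=C/[Zr](Cl)(C1C=CC=C1)C1C=CC=C1 | intermediate
3 | (E)-1-iodoundec-1-ene | CCCCCCCCC/C=C/I | intermediate
4 | prop-2-yn-1-ol | C#CCO | starting material
5 | (E)-tetradec-4-en-2-yn-1-ol | CCCCCCCCC/C=C/C#CCO | intermediate
6 | (E)-1-bromotetradec-4-en-2-yne | CCCCCCCCC/C=C/C#CCBr | intermediate
7 | 2-[(4S)-2,2-dimethyl-1,3-dioxolan-4-yl]ethanol | OCC[C@H]1COC(C)(C)O1 | starting material
8 | tert-butyl{2-[(4S)-2,2-dimethyl-1,3-dioxolan-4-yl]ethoxy}diphenylsilane | CC(C)(C)[Si](c1ccccc1)(c1ccccc1)OCC[C@H]1COC(C)(C)O1 | intermediate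
9 | (2S)-4-[(tert-butyldiphenylsilyl)oxy]butane-1,2-diol | CC(C)(C)[Si](c1ccccc1)(c1ccccc1)OCC[C@H](O)CO | intermediate
10 | (2S)-4-[(tert-butyldiphenylsilyl)oxy]-2-hydroxybutyl 4-methylbenzenesulfonate | CC(C)(C)[Si](c1ccccc1)(c1ccccc1)OCC[C@H](O)COS(=O)(=O)c1ccc(C)cc1 | intermediate
11 | tert-butyl{2-[(2S)-oxiran-2-yl]ethoxy}diphenylsilane | CC(C)(C)[Si](c1ccccc1)(c1ccccc1)OCC[C@H]1CO1 | intermediate
12 | ethoxyacetylene | CCOC#C | starting material
13 | (3R)-1-[(tert-butyldiphenylsilyl)oxy]-6-ethoxyhex-5-yn-3-ol | CC(C)(C)[Si](c1ccccc1)(c1ccccc1)OCC[C@H](O)CC#COCC | intermediate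
14 | (5R)-5-{2-[(tert-butyldiphenylsilyl)oxy]ethyl}oxolan-2-one | CC(C)(C)[Si](c1ccccc1)(c1ccccc1)OCC[C@H]1CCC(=O)O1 | intermediate
15 | 1-{(3R)-5-[(tert-butyldiphenylsilyl)oxy]-3-hydroxypentyl}cyclopropan-1-ol | CC(C)(C)[Si](c1ccccc1)(c1ccccc1)OCC[C@H](O)CCC1(O)CC1 | intermediate
16 | chlorozinc homoenolate (β-zincio ketone, C3 chlorozinc alkoxide) of 17 | Cl[Zn]CCC(=O)CC[C@@H](O[Zn]Cl)CCO[Si](c1ccccc1)(c1ccccc1)C(C)(C)C | intermediate
17 | (3R,12E)-1-[(tert-butyldiphenylsilyl)oxy]-3-hydroxydocos-12-en-10-yn-6-one | CCCCCCCCC/C=C/C#CCCCC(=O)CC[C@@H](O)CCO[Si](c1ccccc1)(c1ccccc1)C(C)(C)C | intermediate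
18 | (3R,12E)-1-[(tert-butyldiphenylsilyl)oxy]-6-oxodocos-12-en-10-yn-3-yl methanesulfonate | CCCCCCCCC/C=C/C#CCCCC(=O)CC[C@@H](OS(C)(=O)=O)CCO[Si](c1ccccc1)(c1ccccc1)C(C)(C)C | intermediate
19 | (3R,12E)-1-[(tert-butyldiphenylsilyl)oxy]-6-hydroperoxy-6-methoxydocos-12-en-10-yn-3-yl methanesulfonate (C6 epimers) | CCCCCCCCC/C=C/C#CCCCC(OC)(OO)CC[C@@H](OS(C)(=O)=O)CCO[Si](c1ccccc1)(c1ccccc1)C(C)(C)C | intermediate
20 | tert-butyl{2-[(3S)-6-[(6E)-hexadec-6-en-4-yn-1-yl]-6-methoxy-1,2-dioxan-3-yl]ethoxy}diphenylsilane (C6 epimers) | CCCCCCCCC/C=C/C#CCCCC1(OC)CC[C@@H](CCO[Si](c2ccccc2)(c2ccccc2)C(C)(C)C)OO1 | intermediate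
21 | tert-butyl{2-[(3S,6R)-6-[(6E)-hexadec-6-en-4-yn-1-yl]-6-methoxy-1,2-dioxan-3-yl]ethoxy}diphenylsilane | CCCCCCCCC/C=C/C#CCCC[C@]1(OC)CC[C@@H](CCO[Si](c2ccccc2)(c2ccccc2)C(C)(C)C)OO1 | intermediate
22 | 2-[(3S,6R)-6-[(6E)-hexadec-6-en-4-yn-1-yl]-6-methoxy-1,2-dioxan-3-yl]ethanol | CCCCCCCCC/C=C/C#CCCC[C@]1(OC)CC[C@@H](CCO)OO1 | intermediate
23 | 2-[(3S,6R)-6-[(6E)-hexadec-6-en-4-yn-1-yl]-6-methoxy-1,2-dioxan-3-yl]acetaldehyde | CCCCCCCCC/C=C/C#CCCC[C@]1(OC)CC[C@@H](CC=O)OO1 | intermediate
24 | 2-[(3S,6R)-6-[(6E)-hexadec-6-en-4-yn-1-yl]-6-methoxy-1,2-dioxan-3-yl]acetic acid | CCCCCCCCC/C=C/C#CCCC[C@]1(OC)CC[C@@H](CC(=O)O)OO1 | target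

**Step count and risks**
Total steps: 14. Longest linear sequence: 11 steps (steps 4–14, from 7 to 24).

Steps most likely to fail:

1. Step 9 (Proposed new method). The delocalised propargylic radical may couple through its allenyl carbon, the nickel homoenolate may undergo β-hydride elimination or protonation to the vinyl or ethyl ketone, or ring opening of the zinc cyclopropoxide may be too slow. The fallback uses known chemistry, sets out from 3 and 14 and comes back at 17. Sonogashira coupling of 3 with pent-4-yn-1-ol would give (E)-hexadec-6-en-4-yn-1-ol F1. Iodination (I2, PPh3, imidazole) would give (E)-1-iodohexadec-6-en-4-yne F2. Iodine–lithium exchange (t-BuLi, Et2O/pentane, −78 °C) would give (E)-hexadec-6-en-4-yn-1-yllithium F3. Mono-addition of F3 to the carbonyl of lactone 14 at −78 °C (stable tetrahedral lithium lactolate) would give 17 after work-up. This forms the C6–CH2 bond instead of the propargylic one.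

2. Step 12. E2 elimination of the secondary mesylate or a slow 6-exo displacement may compete with ring closure, and the acid-mediated epimerisation at C6 may stay incomplete or open the ring. The fallback sets out from 18 and comes back at 21. Intermolecular SN2 displacement of the mesylate by the caesium salt of 2-methoxyprop-2-yl hydroperoxide F4 (made by ozonolysis of 2,3-dimethylbut-2-ene in methanol; CsOH·H2O, DMF, 0 °C) would give, with inversion, (3S,12E)-1-[(tert-butyldiphenylsilyl)oxy]-3-[(2-methoxypropan-2-yl)peroxy]docos-12-en-10-yn-6-one F5. CSA in methanol would then remove the 2-methoxyprop-2-yl group, and the freed C3 hydroperoxide would add to the C6 ketone to give the cyclic peroxyhemiketal (3S)-3-{2-[(tert-butyldiphenylsilyl)oxy]ethyl}-6-[(6E)-hexadec-6-en-4-yn-1-yl]-1,2-dioxan-6-ol F6. Methanolysis of F6 in the same pot would give 21 under thermodynamic control, so the ring would be closed at C6–O instead of C3–O.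

3. Step 11. The three-component condensation may run on to the geminal dihydroperoxide or stop at the dimethyl ketal, and the Lewis acid may promote solvolysis of the mesylate with participation of the C6 oxygen. The fallback sets out from 18 and comes back at 19. Ketalisation (HC(OMe)3, MeOH, PPTS) would give the isolated dimethyl ketal (3R,12E)-1-[(tert-butyldiphenylsilyl)oxy]-6,6-dimethoxydocos-12-en-10-yn-3-yl methanesulfonate F7. Exchange of one methoxy group for OOH with anhydrous ethereal H2O2 and catalytic CSA at 0 °C would then give 19, the oxocarbenium ion being generated without a metal Lewis acid and with a controlled amount of peroxide.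

**Further compounds**
F1 | step 9 | (E)-hexadec-6-en-4-yn-1-ol | CCCCCCCCC/C=C/C#CCCCO
F2 | step 9 | (E)-1-iodohexadec-6-en-4-yne | CCCCCCCCC/C=C/C#CCCCI
F3 | step 9 | (E)-hexadec-6-en-4-yn-1-yllithium | [Li]CCCC#C/C=C/CCCCCCCCC
F4 | step 12 | 2-methoxyprop-2-yl hydroperoxide | COC(C)(C)OO
F5 | step 12 | (3S,12E)-1-[(tert-butyldiphenylsilyl)oxy]-3-[(2-methoxypropan-2-yl)peroxy]docos-12-en-10-yn-6-one | CCCCCCCCC/C=C/C#CCCCC(=O)CC[C@H](OOC(C)(C)OC)CCO[Si](c1ccccc1)(c1ccccc1)C(C)(C)C
F6 | step 12 | (3S)-3-{2-[(tert-butyldiphenylsilyl)oxy]ethyl}-6-[(6E)-hexadec-6-en-4-yn-1-yl]-1,2-dioxan-6-ol | CCCCCCCCC/C=C/C#CCCCC1(O)CC[C@@H](CCO[Si](c2ccccc2)(c2ccccc2)C(C)(C)C)OO1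
F7 | step 11 | (3R,12E)-1-[(tert-butyldiphenylsilyl)oxy]-6,6-dimethoxydocos-12-en-10-yn-3-yl methanesulfonate | CCCCCCCCC/C=C/C#CCCCC(OC)(OC)CC[C@@H](OS(C)(=O)=O)CCO[Si](c1ccccc1)(c1ccccc1)C(C)(C)C
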